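**Plan**

1. Retrosynthesis: the three O-alkyl helpers (methyl on O5 and O5'', isopropyl on O4''') are put back. Unit 1 (unprimed locants) is then cut at O1–C2 and C4–C4a and unit 2 (doubly primed locants) at O1''–C2'', which leads to aryl cinnamate 11. Further cuts: ester C–O, the C2''–C3'' alkene (aldol), the acetyl C–C bond at C4a'', the C8a''–O bond, the cinnamic alkene, the diaryl ether C–O.
2. Forward: diaryl ether by SNAr, cinnamic acid, phenol from the bromide, acetylation of ring A of unit 2, chalcone of unit 2 by aldol, ester with 3,5-dimethoxyphenol. One operation then moves the cinnamoyl group from O1 to C4a and closes ring C of unit 1 and ring C of unit 2. Dealkylation ends the route.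
3. Enabling feature: ring A of unit 1 (C4a, C5–C8, C8a) is a 1,3,5-trioxygenated benzene that comes from 3,5-dimethoxyphenol. Its mirror plane makes the two carbons ortho to O1 identical, so the acyl shift O1→C4a has one outcome and leaves O1–H five atoms from C2 of the enone.
4. Stereochemistry: C2 and C2'' are both created in step 7 under control of one cinchona thiourea catalyst (two independent oxa-Michael closures). Only a low-temperature Lewis-acid dealkylation follows, and no base.
5. Helpers: the methyl group on O5'' keeps ring closure of unit 2 on the one free phenol, the methyl group on O5 comes from the symmetric phenol, and the isopropyl group masks O4'''. All three leave in step 8.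

Key step: step 7

The thiourea is defined as the pseudo-enantiomer, quinine- or quinidine-derived, that gives the (2S) sense at C2 and C2''.

**Route**

Step 1
Reactants: 1 4-bromo-2,6-dimethoxyphenol; 2 4-fluorobenzaldehyde
Product: 3 4-(4-bromo-2,6-dimethoxyphenoxy)benzaldehyde
Conditions: K2CO3, DMF, 120 °C
Reagents that add atoms: none
Why: Nucleophilic aromatic substitution by addition–elimination, in which the phenoxide of 1 displaces the fluoride para to the formyl group of 2 while the aryl bromide stays inert; no stereocentre is formed.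

Step 2
Reactants: 3 4-(4-bromo-2,6-dimethoxyphenoxy)benzaldehyde
Product: 4 (E)-3-[4-(4-bromo-2,6-dimethoxyphenoxy)phenyl]prop-2-enoic acid
Conditions: CH2(CO2H)2, pyridine, piperidine (cat.), 100 °C
Reagents that add atoms: malonic acid, OC(=O)CC(=O)O
Why: Knoevenagel–Doebner condensation, in which the aldehyde condenses with malonic acid and decarboxylation in pyridine gives the (E)-cinnamic acid as the thermodynamic alkene; no stereocentre is formed.

Step 3
Reactants: 4 (E)-3-[4-(4-bromo-2,6-dimethoxyphenoxy)phenyl]prop-2-enoic acid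
Product: 5 (E)-3-[4-(4-hydroxy-2,6-dimethoxyphenoxy)phenyl]prop-2-enoic acid
Conditions: Cu(acac)2 (cat.), N,N'-bis(4-hydroxy-2,6-dimethylphenyl)oxalamide (cat.), LiOH·H2O, DMSO–H2O, 100 °C; then aq. HCl
Reagents that add atoms: lithium hydroxide, [Li+].[OH-]
Why: Ullmann-type copper-catalysed hydroxylation of an aryl bromide with hydroxide, which tolerates the carboxylate and the unhindered electron-rich ring; no stereocentre is formed.

Step 4
Reactants: 5 (E)-3-[4-(4-hydroxy-2,6-dimethoxyphenoxy)phenyl]prop-2-enoic acid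
Product: 7 (E)-3-[4-(3-acetyl-4-hydroxy-2,6-dimethoxyphenoxy)phenyl]prop-2-enoic acid, via aryl acetate 6 (not isolated)
Conditions: Ac2O, BF3·OEt2, 70 °C; then aq. NaOAc, 50 °C
Reagents that add atoms: acetic anhydride, CC(=O)OC(C)=O
Why: O-Acetylation followed by Fries rearrangement, in which the acetyl group shifts to one of the two equivalent ortho carbons (the para carbon is blocked by the aryloxy group) and boron chelation of the ortho-hydroxy ketone drives the shift; no stereocentre is formed.

Step 5
Reactants: 7 (E)-3-[4-(3-acetyl-4-hydroxy-2,6-dimethoxyphenoxy)phenyl]prop-2-enoic acid; 8 4-(propan-2-yloxy)benzaldehyde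
Product: 9 (E)-3-[4-(4-hydroxy-2,6-dimethoxy-3-{(E)-3-[4-(propan-2-yloxy)phenyl]prop-2-enoyl}phenoxy)phenyl]prop-2-enoic acid
Conditions: KOH, EtOH–H2O, 20 °C; then aq. HCl, 0 °C
Reagents that add atoms: none
Why: Claisen–Schmidt condensation, in which the enolate of the methyl ketone adds to the non-enolisable aldehyde 8 and dehydration gives the (E)-enone, while the acid is carried as its carboxylate and the chalcone stays open as its phenoxide; no stereocentre is formed.

Step 6
Reactants: 9 (E)-3-[4-(4-hydroxy-2,6-dimethoxy-3-{(E)-3-[4-(propan-2-yloxy)phenyl]prop-2-enoyl}phenoxy)phenyl]prop-2-enoic acid; 10 3,5-dimethoxyphenol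
Product: 11 3,5-dimethoxyphenyl (E)-3-[4-(4-hydroxy-2,6-dimethoxy-3-{(E)-3-[4-(propan-2-yloxy)phenyl]prop-2-enoyl}phenoxy)phenyl]prop-2-enoate
Conditions: DCC, DMAP (cat.), CH2Cl2, 0 → 20 °C
Reagents that add atoms: none
Why: Steglich esterification, in which the activated cinnamic acid is passed on by DMAP to the free phenol 10 while the hydroxyl of 9 next to the ketone is held in a hydrogen bond and does not compete; no stereocentre is formed.

Step 7
Reactants: 11 3,5-dimethoxyphenyl (E)-3-[4-(4-hydroxy-2,6-dimethoxy-3-{(E)-3-[4-(propan-2-yloxy)phenyl]prop-2-enoyl}phenoxy)phenyl]prop-2-enoate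
Product: 13 (2S)-2-[4-({(2S)-5,7-dimethoxy-4-oxo-2-[4-(propan-2-yloxy)phenyl]chroman-6-yl}oxy)phenyl]-5,7-dimethoxychroman-4-one, via bis-chalcone 12 (not isolated)
Conditions: TiCl4, CH2Cl2, 0 → 40 °C; then cold aq. HCl wash, solvent change to PhMe–CHCl3, N-[3,5-bis(trifluoromethyl)phenyl]thiourea of 9-amino-9-deoxy-epi-quinine or 9-amino-9-deoxy-epi-quinidine (20 mol%; the pseudo-enantiomer that delivers (2S,2''S)-13), 20 °C
Reagents that add atoms: none
Why: TiCl4 activates the aryl ester of 11 so that the cinnamoyl group leaves O1 as a titanium-bound acylium ion pair and re-enters at the neighbouring ortho carbon (the later C4a), which is a Fries rearrangement of an aryl cinnamate to a 2'-hydroxychalcone and gives 12; once titanium is washed out, the cinchona thiourea closes both pyranone rings by intramolecular oxa-Michael addition, the closest known reaction type being the bifunctional-amine-catalysed asymmetric cyclisation of 2'-hydroxychalcones to flavanones. Ring C of unit 1 (bond O1–C2) and ring C of unit 2 (bond O1''–C2'') each close in the 6-endo-trig mode. C2 and C2'' are set under catalyst control: the quinuclidine nitrogen takes the phenol proton, the thiourea holds the enone carbonyl by two hydrogen bonds, and the chiral ion pair leaves one face of each β-carbon open, so that the two remote centres are set independently and in the same (S) sense. The step needs ortho instead of para acyl shift and acyl transfer instead of conjugate addition of the arene, closure of unit 2 through the correct oxygen, and facial selectivity in both closures. The first is secured by the mirror symmetry of the 3,5-dimethoxyphenyl ring (two identical ortho carbons, each between two oxygens) and by delivery from the titanium aryloxide, the second by the methyl group kept on O5'' so that only one phenol flanks that ketone, and the third by the catalyst. Isomers with one wrong centre are diastereomers of 13 and should be removable on purification, which lifts the optical purity of the (2S,2''S) fraction above the selectivity of a single closure.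

Step 8
Reactants: 13 (2S)-2-[4-({(2S)-5,7-dimethoxy-4-oxo-2-[4-(propan-2-yloxy)phenyl]chroman-6-yl}oxy)phenyl]-5,7-dimethoxychroman-4-one
Product: 14 (2S)-5-hydroxy-2-[4-({(2S)-5-hydroxy-2-(4-hydroxyphenyl)-7-methoxy-4-oxochroman-6-yl}oxy)phenyl]-7-methoxychroman-4-one (7,7''-di-O-methyltetrahydrohinokiflavone)
Conditions: BCl3, CH2Cl2, −78 → 0 °C; then H2O
Reagents that add atoms: none
Why: Chelation-controlled ether cleavage, in which BCl3 bound at each C4 carbonyl removes only the neighbouring methyl group on O5 and O5'' and also cleaves the secondary isopropyl ether, while the methyl ethers on O7 and O7'' and the diaryl ether should stay intact and the absence of base keeps C2 and C2'' from ring opening.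

**Compound list**

1 | 4-bromo-2,6-dimethoxyphenol | COc1cc(Br)cc(OC)c1O | starting material
2 | 4-fluorobenzaldehyde | O=Cc1ccc(F)cc1 | starting material
3 | 4-(4-bromo-2,6-dimethoxyphenoxy)benzaldehyde | COc1cc(Br)cc(OC)c1Oc1ccc(C=O)cc1 | intermediate
4 | (E)-3-[4-(4-bromo-2,6-dimethoxyphenoxy)phenyl]prop-2-enoic acid | COc1cc(Br)cc(OC)c1Oc1ccc(/C=C/C(=O)O)cc1 | intermediate
5 | (E)-3-[4-(4-hydroxy-2,6-dimethoxyphenoxy)phenyl]prop-2-enoic acid | COc1cc(O)cc(OC)c1Oc1ccc(/C=C/C(=O)O)cc1 | intermediate
6 | (E)-3-[4-(4-acetoxy-2,6-dimethoxyphenoxy)phenyl]prop-2-enoic acid (aryl acetate, not isolated) | COc1cc(OC(C)=O)cc(OC)c1Oc1ccc(/C=C/C(=O)O)cc1 | intermediate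
7 | (E)-3-[4-(3-acetyl-4-hydroxy-2,6-dimethoxyphenoxy)phenyl]prop-2-enoic acid | COc1cc(O)c(C(C)=O)c(OC)c1Oc1ccc(/C=C/C(=O)O)cc1 | intermediate
8 | 4-(propan-2-yloxy)benzaldehyde | CC(C)Oc1ccc(C=O)cc1 | starting material
9 | (E)-3-[4-(4-hydroxy-2,6-dimethoxy-3-{(E)-3-[4-(propan-2-yloxy)phenyl]prop-2-enoyl}phenoxy)phenyl]prop-2-enoic acid | COc1cc(O)c(C(=O)/C=C/c2ccc(OC(C)C)cc2)c(OC)c1Oc1ccc(/C=C/C(=O)O)cc1 | intermediate
10 | 3,5-dimethoxyphenol | COc1cc(O)cc(OC)c1 | starting material
11 | 3,5-dimethoxyphenyl (E)-3-[4-(4-hydroxy-2,6-dimethoxy-3-{(E)-3-[4-(propan-2-yloxy)phenyl]prop-2-enoyl}phenoxy)phenyl]prop-2-enoate | COc1cc(OC)cc(OC(=O)/C=C/c2ccc(Oc3c(OC)cc(O)c(C(=O)/C=C/c4ccc(OC(C)C)cc4)c3OC)cc2)c1 | intermediate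
12 | (E)-1-(2-hydroxy-4,6-dimethoxyphenyl)-3-[4-(4-hydroxy-2,6-dimethoxy-3-{(E)-3-[4-(propan-2-yloxy)phenyl]prop-2-enoyl}phenoxy)phenyl]prop-2-en-1-one (bis-chalcone, not isolated) | COc1cc(O)c(C(=O)/C=C/c2ccc(Oc3c(OC)cc(O)c(C(=O)/C=C/c4ccc(OC(C)C)cc4)c3OC)cc2)c(OC)c1 | intermediate
13 | (2S)-2-[4-({(2S)-5,7-dimethoxy-4-oxo-2-[4-(propan-2-yloxy)phenyl]chroman-6-yl}oxy)phenyl]-5,7-dimethoxychroman-4-one | COc1cc(OC)c2c(c1)O[C@H](c1ccc(Oc3c(OC)cc4c(c3OC)C(=O)C[C@@H](c3ccc(OC(C)C)cc3)O4)cc1)CC2=O | intermediate
14 | (2S)-5-hydroxy-2-[4-({(2S)-5-hydroxy-2-(4-hydroxyphenyl)-7-methoxy-4-oxochroman-6-yl}oxy)phenyl]-7-methoxychroman-4-one (7,7''-di-O-methyltetrahydrohinokiflavone) | COc1cc(O)c2c(c1)O[C@H](c1ccc(Oc3c(OC)cc4c(c3O)C(=O)C[C@@H](c3ccc(O)cc3)O4)cc1)CC2=O | target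

**Count**

Total steps: 8. Longest linear sequence: 8 steps (1 to 14).

**Steps most likely to fail**

Step 7. The cinnamoyl group may add through its β-carbon to the electron-rich ring (conjugate hydroarylation) or shift to the para carbon instead of the ortho carbon. The double ring closure may also show poor facial selectivity that is further eroded by reversible ring opening. The fallback sets out from 9 and comes back at 13. Acid 9 is converted with (COCl)2 and cat. DMF into the acid chloride of 9 F1. F1 acylates 1,3,5-trimethoxybenzene (SnCl4, CH2Cl2, 0 °C), whose three ring carbons are equivalent and which has no phenol oxygen to compete, and this Friedel–Crafts acylation gives the 2',4',6'-trimethoxy bis-chalcone F2. BCl3 (CH2Cl2, −78 °C) then removes by chelation one methyl group ortho to the new ketone and gives 12. Bis-chalcone 12 is closed without a chiral catalyst (NaOAc, EtOH, reflux) to the mixture of the four stereoisomers of 13 F3. Asymmetric transfer hydrogenation with RhCl(Cp*)[(R,R)-TsDPEN] and HCO2H–Et3N in EtOAc at 20 °C is expected to reduce every ring of (2R) configuration to its cis-(2R,4R) carbinol. The unwanted isomers should then leave on chromatography as the carbinol of the (2R,2''S) isomer F4, the carbinol of the (2S,2''R) isomer F5 and the dicarbinol of the (2R,2''R) isomer F6, while unreduced (2S,2''S)-13 is recovered and enters step 8.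

Step 4. Under BF3 the cinnamic acid may compete as an acyl donor, or the electron-rich ring may add to its double bond, so that oligomers form in place of the acetyl shift. The fallback sets out from 5 and comes back at 7. A Houben–Hoesch reaction of 5 with MeCN, ZnCl2 and HCl gas in Et2O at 0 °C gives the ketiminium chloride F7, which is hydrolysed in water at 80 °C to 7. A nitrilium electrophile replaces the acyl cation, and the carboxylic acid takes no part.

Step 3. Oxidative addition at the electron-rich aryl bromide may be slow, and the electron-rich phenolate may be oxidised at 100 °C. The fallback sets out from 4 and comes back at 5. Miyaura borylation of 4 (B2pin2, Pd(dppf)Cl2, KOAc, dioxane, 90 °C) gives the pinacol boronate F8, and oxidation with NaBO3·4H2O in THF–H2O at 20 °C gives 5. The C–O bond is made by migration of the aryl group from boron to oxygen instead of by copper catalysis.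

**Further compounds**

F1 | step 7 | (E)-3-[4-(4-hydroxy-2,6-dimethoxy-3-{(E)-3-[4-(propan-2-yloxy)phenyl]prop-2-enoyl}phenoxy)phenyl]prop-2-enoyl chloride | COc1cc(O)c(C(=O)/C=C/c2ccc(OC(C)C)cc2)c(OC)c1Oc1ccc(/C=C/C(Cl)=O)cc1
F2 | step 7 | (E)-3-[4-(4-hydroxy-2,6-dimethoxy-3-{(E)-3-[4-(propan-2-yloxy)phenyl]prop-2-enoyl}phenoxy)phenyl]-1-(2,4,6-trimethoxyphenyl)prop-2-en-1-one | COc1cc(OC)c(C(=O)/C=C/c2ccc(Oc3c(OC)cc(O)c(C(=O)/C=C/c4ccc(OC(C)C)cc4)c3OC)cc2)c(OC)c1
F3 | step 7 | mixture of the four stereoisomers of 13 (no configuration defined at C2 and C2'') | COc1cc(OC)c2c(c1)OC(c1ccc(Oc3c(OC)cc4c(c3OC)C(=O)CC(c3ccc(OC(C)C)cc3)O4)cc1)CC2=O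
F4 | step 7 | (2S)-6-{4-[(2R,4R)-4-hydroxy-5,7-dimethoxychroman-2-yl]phenoxy}-5,7-dimethoxy-2-[4-(propan-2-yloxy)phenyl]chroman-4-one | COc1cc(OC)c2c(c1)O[C@@H](c1ccc(Oc3c(OC)cc4c(c3OC)C(=O)C[C@@H](c3ccc(OC(C)C)cc3)O4)cc1)C[C@H]2O
F5 | step 7 | (2S)-2-[4-({(2R,4R)-4-hydroxy-5,7-dimethoxy-2-[4-(propan-2-yloxy)phenyl]chroman-6-yl}oxy)phenyl]-5,7-dimethoxychroman-4-one | COc1cc(OC)c2c(c1)O[C@H](c1ccc(Oc3c(OC)cc4c(c3OC)[C@H](O)C[C@H](c3ccc(OC(C)C)cc3)O4)cc1)CC2=O
F6 | step 7 | (2R,4R)-6-{4-[(2R,4R)-4-hydroxy-5,7-dimethoxychroman-2-yl]phenoxy}-5,7-dimethoxy-2-[4-(propan-2-yloxy)phenyl]chroman-4-ol | COc1cc(OC)c2c(c1)O[C@@H](c1ccc(Oc3c(OC)cc4c(c3OC)[C@H](O)C[C@H](c3ccc(OC(C)C)cc3)O4)cc1)C[C@H]2O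
F7 | step 4 | 1-{3-[4-((E)-2-carboxyethenyl)phenoxy]-6-hydroxy-2,4-dimethoxyphenyl}ethaniminium chloride | COc1cc(O)c(C(C)=[NH2+])c(OC)c1Oc1ccc(/C=C/C(=O)O)cc1.[Cl-]
F8 | step 3 | (E)-3-{4-[2,6-dimethoxy-4-(4,4,5,5-tetramethyl-1,3,2-dioxaborolan-2-yl)phenoxy]phenyl}prop-2-enoic acid | COc1cc(B2OC(C)(C)C(C)(C)O2)cc(OC)c1Oc1ccc(/C=C/C(=O)O)cc1
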